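**Retrosynthetic overview**

1. Numbering is that of labdanes: ring A = C1–C5 + C10, ring B = C5–C10, side chain C11–C16 on C9, C17 on C8. The feature used: C10 is quaternary, and its ring A neighbours C1 and C5 are equivalent in a 4-methyl-4-alkylcyclohexa-2,5-dienone. Joining the aldehyde carbon C6 of a C9–C8(ketal)–C7–C6 chain to one β-carbon (C5) therefore closes ring B and fixes C10 without making a bond at C10.
2. 37 ⇒ 35 (desilylation; C17 CH2OH → CHO) ⇒ 33 (hydrolysis; Me2CuLi on the ynoate gives the 13Z alkene) ⇒ 30 (hydroxymethyl anion adds to C8=O anti to CH3-10) ⇒ 28 (conjugate propargylation at C11; H-9 by protonation anti to CH3-10) ⇒ 25.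
3. 25 ⇒ trans-decalone 21 (H-5 by hydrogenation of the 4,4-dimethyl-5-ene 20; gem-dimethyl through the dienolate of the 1,4-dien-3-one 18) ⇒ 17 ⇒ (C6 deoxygenation) Stetter adduct 14.
4. 14 ⇒ (C5–C6, carbene-catalysed Stetter desymmetrisation) dienone aldehyde 13 ⇒ (Robinson annulation with methyl vinyl ketone) aldehyde 7 ⇒ β-keto ester 3 ⇒ 3-methylpent-4-enoic acid.
5. Ring order: ring A first (as the cyclohexadienone), ring B second (step 7).

Key step: step 7

Assumption: the sense of induction of the triazolium salt is not predicted here; the enantiomer of the salt (both come from the enantiomers of cis-1-amino-2-indanol) is used that gives (10R)-14.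
Remark: the Stetter adduct is written cis-fused, as the tether dictates. With the 1-en-3-one in ring A neither ring fusion is clearly favoured at equilibrium, so C5 is not set by epimerisation; it is made trigonal in step 11 and set in step 13. Compounds 1–12 are racemic or achiral.

**Route**

Step 1
Reactants: 1 3-methylpent-4-enoic acid
Product: 3 ethyl 5-methyl-3-oxohept-6-enoate, via acyl imidazolide 2 (not isolated)
Conditions: CDI, THF, rt; then KO2CCH2CO2Et, MgCl2, Et3N, MeCN, rt to 50 °C; aq. HCl
Reagents that add atoms: potassium ethyl malonate CCOC(=O)CC(=O)[O-].[K+]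
Why: A Masamune–Brooks chain extension (C-acylation of the magnesium malonate half-ester by the acyl imidazolide, then decarboxylation) should give the β-keto ester under conditions that leave the terminal alkene alone; the CH(CH3) centre is racemic and later becomes C10.

Step 2
Reactants: 3 ethyl 5-methyl-3-oxohept-6-enoate
Product: 4 ethyl [2-(2-methylbut-3-enyl)-1,3-dioxolan-2-yl]acetate
Conditions: HOCH2CH2OH, TsOH·H2O (cat.), benzene, reflux, Dean–Stark
Reagents that add atoms: ethylene glycol OCCO
Why: Acid-catalysed ketalisation with azeotropic removal of water masks the future C8 ketone as the dioxolane, a standard protection of β-keto esters.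

Step 3
Reactants: 4 ethyl [2-(2-methylbut-3-enyl)-1,3-dioxolan-2-yl]acetate
Product: 5 2-[2-(2-methylbut-3-enyl)-1,3-dioxolan-2-yl]ethanol
Conditions: LiAlH4, THF, 0 °C; aqueous work-up
Reagents that add atoms: none
Why: Hydride reduction of the ester gives the primary alcohol (future C6), and ketal and isolated alkene are inert to LiAlH4.

Step 4
Reactants: 5 2-[2-(2-methylbut-3-enyl)-1,3-dioxolan-2-yl]ethanol
Product: 7 3-[2-(2-hydroxyethyl)-1,3-dioxolan-2-yl]-2-methylpropanal, via ozonide 6 (not isolated)
Conditions: O3, CH2Cl2, −78 °C; then Me2S, −78 °C to rt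
Reagents that add atoms: ozone [O-][O+]=O
Why: Ozonolysis of the terminal alkene with reductive work-up should unveil the α-methyl aldehyde while the free alcohol and the ketal stay untouched.

Step 5
Reactants: 7 3-[2-(2-hydroxyethyl)-1,3-dioxolan-2-yl]-2-methylpropanal; 8 methyl vinyl ketone
Product: 11 4-{[2-(2-hydroxyethyl)-1,3-dioxolan-2-yl]methyl}-4-methylcyclohex-2-enone, via enamine 9 (not isolated), via keto aldehyde 10 (not isolated)
Conditions: pyrrolidine, 4 Å MS, toluene, rt; 8, 0 °C to rt; H2O; then KOH (cat.), MeOH, 50 °C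
Reagents that add atoms: none
Why: Robinson annulation through the pyrrolidine enamine: Michael addition of the α-branched enamine to methyl vinyl ketone forms the quaternary carbon (future C10, racemic here) and base-mediated aldol condensation closes ring A as the 4,4-disubstituted cyclohexenone.

Step 6
Reactants: 11 4-{[2-(2-hydroxyethyl)-1,3-dioxolan-2-yl]methyl}-4-methylcyclohex-2-enone
Product: 13 {2-[(1-methyl-4-oxocyclohexa-2,5-dienyl)methyl]-1,3-dioxolan-2-yl}acetaldehyde, via enone aldehyde 12 (not isolated)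
Conditions: IBX (4 equiv), DMSO, 25 °C, then 80 °C
Reagents that add atoms: none
Why: IBX should first oxidise the primary alcohol to the aldehyde and on heating dehydrogenate the enone to the cross-conjugated dienone (IBX dehydrogenation of ketones through their enols); the aldehyde cannot be desaturated because C8 bears no hydrogen, and C10 becomes a prochiral centre.

Step 7
Reactants: 13 {2-[(1-methyl-4-oxocyclohexa-2,5-dienyl)methyl]-1,3-dioxolan-2-yl}acetaldehyde
Product: 14 (10R)-8,8-ethylenedioxy-10-methyl-cis-decal-1-ene-3,6-dione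
Conditions: aminoindanol-derived N-pentafluorophenyl triazolium tetrafluoroborate C18H11BF9N3O (15 mol%), KN(SiMe3)2 (12 mol%), toluene (0.02 M), 23 °C
Reagents that add atoms: none
Why: The carbene formed from the triazolium salt adds to the C6 aldehyde, proton transfer gives the enaminol (acyl anion equivalent), this attacks C5 of one enone arm, and protonation at C4 with loss of the carbene gives the 1,4-diketone. The closest known reaction is the enantioselective intramolecular Stetter desymmetrisation of 4,4-disubstituted cyclohexa-2,5-dienones with chiral triazolium precatalysts. Ring B is closed by C5–C6 bond formation in a 6-exo-trig conjugate addition. C10 is set by the catalyst, which chooses between the enantiotopic β-carbons C5 and C1; C5 is set by the tether, which reaches only the dienone face on which it sits, so H-5 should be cis to CH3-10. The step needs enantiotopic-group selection and chemoselectivity over aldehyde self-condensation; the two identical enone arms of the achiral substrate, the use of less base than triazolium salt (no free amide to enolise the aldehyde or open the ketal) and high dilution should secure these. The C5 configuration is not relied on, because C5 becomes trigonal in step 11 and is set in step 13.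

Step 8
Reactants: 14 (10R)-8,8-ethylenedioxy-10-methyl-cis-decal-1-ene-3,6-dione
Product: 15 8,8-ethylenedioxy-6-hydroxy-10-methyl-cis-decal-1-en-3-one
Conditions: NaBH4, MeOH/CH2Cl2 (1:1), −78 °C
Reagents that add atoms: none
Why: Chemoselective carbonyl reduction: NaBH4 at low temperature reduces a saturated ketone faster than a conjugated enone, hydride arriving on the less hindered face to give mainly the alcohol trans to CH3-10, a centre that is removed in step 10.

Step 9
Reactants: 15 8,8-ethylenedioxy-6-hydroxy-10-methyl-cis-decal-1-en-3-one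
Product: 16 O-(C6) imidazole-1-carbothioate of 15
Conditions: 1,1'-thiocarbonyldiimidazole, DMAP (cat.), 1,2-dichloroethane, 80 °C
Reagents that add atoms: 1,1'-thiocarbonyldiimidazole S=C(n1ccnc1)n1ccnc1
Why: Thioacylation of the secondary alcohol gives the imidazolyl thiocarbonate needed for radical deoxygenation.

Step 10
Reactants: 16 O-(C6) imidazole-1-carbothioate of 15
Product: 17 8,8-ethylenedioxy-10-methyl-cis-decal-1-en-3-one
Conditions: Bu3SnH, AIBN (cat.), toluene, 90 °C
Reagents that add atoms: none
Why: Barton–McCombie deoxygenation: the stannyl radical adds to sulfur, the C6–O bond fragments and the secondary C6 radical takes hydrogen from Bu3SnH, which should leave enone and ketal intact.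

Step 11
Reactants: 17 8,8-ethylenedioxy-10-methyl-cis-decal-1-en-3-one
Product: 18 8,8-ethylenedioxy-10-methyldecala-1,4-dien-3-one
Conditions: IBX (1.3 equiv), DMSO/toluene, 65–70 °C
Reagents that add atoms: none
Why: IBX dehydrogenation of the enone across C4–C5 gives the cross-conjugated 1,4-dien-3-one, which makes C5 trigonal so that either C5 epimer of 17 leads to the same compound.

Step 12
Reactants: 18 8,8-ethylenedioxy-10-methyldecala-1,4-dien-3-one
Product: 20 8,8-ethylenedioxy-4,4,10-trimethyldecala-1,5-dien-3-one, via monomethyl dienone 19 (not isolated)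
Conditions: KOtBu (3 equiv), MeI (excess), tBuOH/THF, 0 °C to rt
Reagents that add atoms: iodomethane CI
Why: Deprotonation at C6 gives the extended dienolate, which is methylated twice at C4 with shift of the double bond to C5=C6 (the classical α,α-dimethylation of steroidal 4-en-3-ones), C4 being the only position that can be alkylated.

Step 13
Reactants: 20 8,8-ethylenedioxy-4,4,10-trimethyldecala-1,5-dien-3-one
Product: 21 8,8-ethylenedioxy-4,4,10-trimethyl-trans-decalin-3-one
Conditions: H2 (4 atm), 10% Pd/C, EtOAc, rt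
Reagents that add atoms: none
Why: Heterogeneous hydrogenation saturates C1=C2 and the hindered C5=C6; hydrogen should add to C5=C6 on the face opposite the axial CH3-10, as in the hydrogenation of 4,4-dimethyl-5-ene steroids, which sets H-5 trans to CH3-10.

Step 14
Reactants: 21 8,8-ethylenedioxy-4,4,10-trimethyl-trans-decalin-3-one
Product: 23 3-hydroxy-4,4,10-trimethyl-trans-decalin-8-one, via hydroxy ketal 22 (not isolated)
Conditions: NaBH4, MeOH, 0 °C; then 2 M aq. HCl, THF, rt
Reagents that add atoms: water O
Why: Hydride reduction then ketal hydrolysis: NaBH4 should attack the 4,4-dimethyl-3-ketone axially, away from the axial C4 methyl group, to give the equatorial alcohol (OH cis to CH3-10), and the acid frees the C8 ketone.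

Step 15
Reactants: 23 3-hydroxy-4,4,10-trimethyl-trans-decalin-8-one
Product: 24 3-(tert-butyldimethylsilyloxy)-4,4,10-trimethyl-trans-decalin-8-one
Conditions: TBSOTf, 2,6-lutidine, CH2Cl2, −78 to −20 °C
Reagents that add atoms: tert-butyldimethylsilyl triflate CC(C)(C)[Si](C)(C)OS(=O)(=O)C(F)(F)F
Why: Silylation of the hindered equatorial alcohol protects O3 against the bases and organometallic reagents of the following steps.

Step 16
Reactants: 24 3-(tert-butyldimethylsilyloxy)-4,4,10-trimethyl-trans-decalin-8-one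
Product: 25 3-(tert-butyldimethylsilyloxy)-4,4,10-trimethyl-trans-decal-6-en-8-one
Conditions: IBX (1.5 equiv), DMSO/toluene, 70 °C
Reagents that add atoms: none
Why: IBX dehydrogenation of the ketone can only introduce C6=C7, because the other α-carbon C9 has the quaternary C10 as neighbour; the enone then confines later enolisation to C9.

Step 17
Reactants: 25 3-(tert-butyldimethylsilyloxy)-4,4,10-trimethyl-trans-decal-6-en-8-one
Product: 28 3-(tert-butyldimethylsilyloxy)-4,4,10-trimethyl-9-methylene-trans-decal-6-en-8-one, via Mannich base 26 (not isolated), via methiodide 27 (not isolated)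
Conditions: LiN(iPr)2, THF, −78 °C; CH2=NMe2+ I−, −78 to 0 °C; MeI, CH2Cl2, rt; aq. NaHCO3, CH2Cl2, rt
Reagents that add atoms: N,N-dimethylmethyleneiminium iodide C=[N+](C)C.[I-]
Why: Kinetic α′-deprotonation of the enone at C9 and a Mannich reaction with the iminium salt, then N-methylation and base-induced elimination of trimethylamine, should give the exocyclic C9=C11 enone, which leaves no stereocentre at C9.

Step 18
Reactants: 28 3-(tert-butyldimethylsilyloxy)-4,4,10-trimethyl-9-methylene-trans-decal-6-en-8-one
Product: 29 9-(but-3-ynyl)-3-(tert-butyldimethylsilyloxy)-4,4,10-trimethyl-trans-decal-6-en-8-one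
Conditions: CH2=C=CHSnBu3, TiCl4, CH2Cl2, −78 °C; aq. NaHCO3 at −78 °C
Reagents that add atoms: tributyl(propa-1,2-dienyl)stannane C=C=C[Sn](CCCC)(CCCC)CCCC
Why: Lewis acid-promoted conjugate propargylation: the allenylstannane should attack the unhindered C11 terminus through its CH2 end (SE2′) with loss of tin to give the terminal alkyne, and the enolate is protonated at C9 on the face opposite the axial CH3-10, which places the side chain cis to CH3-10.

Step 19
Reactants: 29 9-(but-3-ynyl)-3-(tert-butyldimethylsilyloxy)-4,4,10-trimethyl-trans-decal-6-en-8-one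
Product: 30 9-(but-3-ynyl)-3-(tert-butyldimethylsilyloxy)-4,4,10-trimethyl-trans-decalin-8-one
Conditions: K[sBu3BH], THF, −78 °C; aq. NH4Cl at −78 °C
Reagents that add atoms: none
Why: Conjugate reduction: the bulky trialkylborohydride should reduce the β-unsubstituted cyclohexenone in the 1,4 sense and the enolate is protonated at C7 on cold work-up, so C9 is not touched and the alkyne survives.

Step 20
Reactants: 30 9-(but-3-ynyl)-3-(tert-butyldimethylsilyloxy)-4,4,10-trimethyl-trans-decalin-8-one
Product: 32 9-(but-3-ynyl)-8-(hydroxymethyl)-3-(tert-butyldimethylsilyloxy)-4,4,10-trimethyl-trans-decalin-8-ol, via hydroxysilane 31 (not isolated)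
Conditions: (iPrO)Me2SiCH2MgCl (3 equiv), THF, 0 °C; then 30% H2O2, KF, KHCO3, MeOH/THF, rt
Reagents that add atoms: (isopropoxydimethylsilyl)methylmagnesium chloride CC(C)O[Si](C)(C)C[Mg]Cl; hydrogen peroxide OO
Why: The silylmethyl Grignard reagent (a hydroxymethyl anion equivalent) should add to the C8 ketone from the face opposite the axial CH3-10, so that C17 is equatorial and the hydroxyl axial (cis to CH3-10), and Tamao–Fleming oxidation turns C–Si into C–OH.

Step 21
Reactants: 32 9-(but-3-ynyl)-8-(hydroxymethyl)-3-(tert-butyldimethylsilyloxy)-4,4,10-trimethyl-trans-decalin-8-ol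
Product: 33 methyl 13-ynoate with the 8,17-diol as cyclic carbonate
Conditions: n-BuLi (3.3 equiv), THF, −78 °C; ClCO2Me (4 equiv), −78 to −20 °C
Reagents that add atoms: methyl chloroformate COC(=O)Cl
Why: Acylation of the trianion with methyl chloroformate puts the ester carbon C15 on the acetylide and converts the 1,2-diol into its cyclic carbonate, the excess chloroformate trapping the methoxide set free on ring closure.

Step 22
Reactants: 33 methyl 13-ynoate with the 8,17-diol as cyclic carbonate
Product: 34 methyl (13Z)-enoate with the 8,17-diol as cyclic carbonate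
Conditions: Me2CuLi (from CuI and MeLi, 3 equiv), THF, −78 °C; MeOH then aq. NH4Cl at −78 °C
Reagents that add atoms: lithium dimethylcuprate [Li+].C[Cu-]C
Why: Syn-carbocupration of the ynoate by the methyl cuprate and protonation of the vinylcopper species at low temperature with retention should place CH3-16 trans to the ester, which is the 13Z geometry.

Step 23
Reactants: 34 methyl (13Z)-enoate with the 8,17-diol as cyclic carbonate
Product: 35 (13Z)-3-(tert-butyldimethylsilyloxy)-8,17-dihydroxylabd-13-en-15-oic acid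
Conditions: LiOH, THF/MeOH/H2O, rt to 40 °C; aq. HCl to pH 3
Reagents that add atoms: lithium hydroxide [Li+].[OH-]
Why: Saponification cleaves the methyl ester and the cyclic carbonate, while the hindered silyl ether and the Z-alkene are stable to hydroxide.

Step 24
Reactants: 35 (13Z)-3-(tert-butyldimethylsilyloxy)-8,17-dihydroxylabd-13-en-15-oic acid
Product: 36 (13Z)-3-(tert-butyldimethylsilyloxy)-8-hydroxy-17-oxolabd-13-en-15-oic acid
Conditions: IBX (1.5 equiv), DMSO, rt
Reagents that add atoms: none
Why: IBX oxidation of alcohols: the primary alcohol of the 1,2-diol should be oxidised to the aldehyde without cleavage of the glycol C–C bond, the tertiary alcohol cannot be oxidised and the secondary one is still silylated.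

Step 25
Reactants: 36 (13Z)-3-(tert-butyldimethylsilyloxy)-8-hydroxy-17-oxolabd-13-en-15-oic acid
Product: 37 CNP0273710.1
Conditions: 48% aq. HF, MeCN, rt
Reagents that add atoms: none
Why: Fluoride-mediated cleavage of the Si–O bond under mildly acidic conditions should free the C3 hydroxyl without affecting the α-hydroxy aldehyde, the tertiary alcohol or the Z-enoic acid.

**Compound list**

1 | 3-methylpent-4-enoic acid (racemic) | C=CC(C)CC(=O)O | starting material
2 | 1-(3-methylpent-4-enoyl)imidazole | C=CC(C)CC(=O)n1ccnc1 | intermediate (not isolated)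
3 | ethyl 5-methyl-3-oxohept-6-enoate (racemic) | CCOC(=O)CC(=O)CC(C)C=C | intermediate
4 | ethyl [2-(2-methylbut-3-enyl)-1,3-dioxolan-2-yl]acetate (racemic) | CCOC(=O)CC1(CC(C)C=C)OCCO1 | intermediate
5 | 2-[2-(2-methylbut-3-enyl)-1,3-dioxolan-2-yl]ethanol (racemic) | OCCC1(CC(C)C=C)OCCO1 | intermediate
6 | ozonide of 5: 2-{2-[2-(1,2,4-trioxolan-3-yl)propyl]-1,3-dioxolan-2-yl}ethanol | OCCC1(CC(C)C2OCOO2)OCCO1 | intermediate (not isolated)
7 | 3-[2-(2-hydroxyethyl)-1,3-dioxolan-2-yl]-2-methylpropanal (racemic) | O=CC(C)CC1(CCO)OCCO1 | intermediate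
8 | methyl vinyl ketone (but-3-en-2-one) | CC(=O)C=C | starting material
9 | pyrrolidine enamine of 7 (E) | OCCC1(C/C(C)=C/N2CCCC2)OCCO1 | intermediate (not isolated)
10 | 2-{[2-(2-hydroxyethyl)-1,3-dioxolan-2-yl]methyl}-2-methyl-5-oxohexanal (racemic) | O=CC(C)(CCC(C)=O)CC1(CCO)OCCO1 | intermediate (not isolated)
11 | 4-{[2-(2-hydroxyethyl)-1,3-dioxolan-2-yl]methyl}-4-methylcyclohex-2-enone (racemic) | CC1(CC2(CCO)OCCO2)C=CC(=O)CC1 | intermediate
12 | {2-[(1-methyl-4-oxocyclohex-2-enyl)methyl]-1,3-dioxolan-2-yl}acetaldehyde (racemic) | CC1(CC2(CC=O)OCCO2)C=CC(=O)CC1 | intermediate (not isolated)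
13 | {2-[(1-methyl-4-oxocyclohexa-2,5-dienyl)methyl]-1,3-dioxolan-2-yl}acetaldehyde (achiral Stetter precursor) | O=CCC1(OCCO1)CC2(C)C=CC(=O)C=C2 | intermediate
14 | (10R)-8,8-ethylenedioxy-10-methyl-cis-decal-1-ene-3,6-dione; H-5 cis to CH3-10 | C1[C@]2(C)C=CC(=O)C[C@@H]2C(=O)CC13OCCO3 | intermediate
15 | 8,8-ethylenedioxy-6-hydroxy-10-methyl-cis-decal-1-en-3-one; 6-OH trans to CH3-10 (expected major epimer) | C1[C@]2(C)C=CC(=O)C[C@@H]2[C@H](O)CC13OCCO3 | intermediate
16 | O-(C6) imidazole-1-carbothioate of 15 | C1[C@]2(C)C=CC(=O)C[C@@H]2[C@H](OC(=S)n4ccnc4)CC13OCCO3 | intermediate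
17 | 8,8-ethylenedioxy-10-methyl-cis-decal-1-en-3-one; H-5 cis to CH3-10 | C1[C@]2(C)C=CC(=O)C[C@@H]2CCC13OCCO3 | intermediate
18 | 8,8-ethylenedioxy-10-methyldecala-1,4-dien-3-one; only C10 stereogenic | C1[C@]2(C)C=CC(=O)C=C2CCC13OCCO3 | intermediate
19 | 8,8-ethylenedioxy-4,10-dimethyldecala-1,5-dien-3-one (C4 epimers) | C1[C@]2(C)C=CC(=O)C(C)C2=CCC13OCCO3 | intermediate (not isolated)
20 | 8,8-ethylenedioxy-4,4,10-trimethyldecala-1,5-dien-3-one | C1[C@]2(C)C=CC(=O)C(C)(C)C2=CCC13OCCO3 | intermediate
21 | 8,8-ethylenedioxy-4,4,10-trimethyl-trans-decalin-3-one; H-5 trans to CH3-10 | C1[C@]2(C)CCC(=O)C(C)(C)[C@H]2CCC13OCCO3 | intermediate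
22 | 8,8-ethylenedioxy-4,4,10-trimethyl-trans-decalin-3-ol; 3-OH equatorial, cis to CH3-10 | C1[C@]2(C)CC[C@@H](O)C(C)(C)[C@H]2CCC13OCCO3 | intermediate (not isolated)
23 | 3-hydroxy-4,4,10-trimethyl-trans-decalin-8-one; 3-OH cis to CH3-10 | C1[C@]2(C)CC[C@@H](O)C(C)(C)[C@H]2CCC1=O | intermediate
24 | 3-(tert-butyldimethylsilyloxy)-4,4,10-trimethyl-trans-decalin-8-one | C1[C@]2(C)CC[C@@H](O[Si](C)(C)C(C)(C)C)C(C)(C)[C@H]2CCC1=O | intermediate
25 | 3-(tert-butyldimethylsilyloxy)-4,4,10-trimethyl-trans-decal-6-en-8-one | C1[C@]2(C)CC[C@@H](O[Si](C)(C)C(C)(C)C)C(C)(C)[C@H]2C=CC1=O | intermediate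
26 | 9-(dimethylaminomethyl) derivative of 25; CH2N trans to CH3-10 | CN(C)C[C@@H]1[C@]2(C)CC[C@@H](O[Si](C)(C)C(C)(C)C)C(C)(C)[C@H]2C=CC1=O | intermediate (not isolated)
27 | trimethylammonium iodide of 26 | C[N+](C)(C)C[C@@H]1[C@]2(C)CC[C@@H](O[Si](C)(C)C(C)(C)C)C(C)(C)[C@H]2C=CC1=O.[I-] | intermediate (not isolated)
28 | 3-(tert-butyldimethylsilyloxy)-4,4,10-trimethyl-9-methylene-trans-decal-6-en-8-one | C=C1[C@]2(C)CC[C@@H](O[Si](C)(C)C(C)(C)C)C(C)(C)[C@H]2C=CC1=O | intermediate
29 | 9-(but-3-ynyl)-3-(tert-butyldimethylsilyloxy)-4,4,10-trimethyl-trans-decal-6-en-8-one; side chain cis to CH3-10 | C#CCC[C@H]1[C@]2(C)CC[C@@H](O[Si](C)(C)C(C)(C)C)C(C)(C)[C@H]2C=CC1=O | intermediate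
30 | 9-(but-3-ynyl)-3-(tert-butyldimethylsilyloxy)-4,4,10-trimethyl-trans-decalin-8-one; side chain cis to CH3-10 | C#CCC[C@H]1[C@]2(C)CC[C@@H](O[Si](C)(C)C(C)(C)C)C(C)(C)[C@H]2CCC1=O | intermediate
31 | 8-[(isopropoxydimethylsilyl)methyl] carbinol from 30; 8-OH cis to CH3-10 | C#CCC[C@H]1[C@]2(C)CC[C@@H](O[Si](C)(C)C(C)(C)C)C(C)(C)[C@H]2CC[C@]1(O)C[Si](C)(C)OC(C)C | intermediate (not isolated)
32 | 9-(but-3-ynyl)-8-(hydroxymethyl)-3-(tert-butyldimethylsilyloxy)-4,4,10-trimethyl-trans-decalin-8-ol; 8-OH axial and cis to CH3-10 | C#CCC[C@H]1[C@]2(C)CC[C@@H](O[Si](C)(C)C(C)(C)C)C(C)(C)[C@H]2CC[C@]1(O)CO | intermediate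
33 | methyl 13-ynoate; 8,17-diol as spiro cyclic carbonate; 3-O-TBS | COC(=O)C#CCC[C@H]1[C@]2(C)CC[C@@H](O[Si](C)(C)C(C)(C)C)C(C)(C)[C@H]2CC[C@]13COC(=O)O3 | intermediate
34 | methyl (13Z)-enoate; 8,17-diol as spiro cyclic carbonate; 3-O-TBS | C/C(=C/C(=O)OC)CC[C@H]1[C@]2(C)CC[C@@H](O[Si](C)(C)C(C)(C)C)C(C)(C)[C@H]2CC[C@]13COC(=O)O3 | intermediate
35 | (13Z)-3-(tert-butyldimethylsilyloxy)-8,17-dihydroxylabd-13-en-15-oic acid | C/C(=C/C(=O)O)CC[C@H]1[C@]2(C)CC[C@@H](O[Si](C)(C)C(C)(C)C)C(C)(C)[C@H]2CC[C@]1(O)CO | intermediate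
36 | (13Z)-3-(tert-butyldimethylsilyloxy)-8-hydroxy-17-oxolabd-13-en-15-oic acid | C/C(=C/C(=O)O)CC[C@H]1[C@]2(C)CC[C@@H](O[Si](C)(C)C(C)(C)C)C(C)(C)[C@H]2CC[C@]1(O)C=O | intermediate
37 | CNP0273710.1: (13Z)-3,8-dihydroxy-17-oxolabd-13-en-15-oic acid; 3-OH, 8-OH, the C9 side chain and CH3-10 on one face; H-5, H-9 and the formyl group on the other | C/C(=C/C(=O)O)CC[C@H]1[C@]2(C)CC[C@@H](O)C(C)(C)[C@H]2CC[C@]1(O)C=O | target

**Step count and risks**

Total step count: 25. Longest linear sequence: 25 steps (1 to 37); the route is fully linear.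

Steps most likely to fail:

1. Step 7 (key step). What may go wrong: the catalyst may discriminate poorly between the two enantiotopic enone arms, or the 6-exo closure may be slow enough for aldehyde self-condensation to win. The fallback sets out from methyl vinyl ketone 8 and comes back to the route at 21. 1,4-Dioxaspiro[4.5]decan-8-one is methylated (LiN(iPr)2, MeI) to 7-methyl-1,4-dioxaspiro[4.5]decan-8-one F1. Condensation with (S)-1-phenylethylamine gives the imine F2, whose enamine tautomer adds to 8 at the methyl-bearing carbon under control of the auxiliary. Hydrolysis (aq. AcOH) gives the (S)-configured 2-methyl-2-(3-oxobutyl) ketone F3, and NaOMe in MeOH closes ring A by aldol condensation to the 4-en-3-one F4. KOtBu and MeI give the 4,4-dimethyl-5-en-3-one F5, and hydrogenation (H2, Pd/C) gives 21.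

2. Step 18. What may go wrong: the stannane may attack the wrong terminus of the cross-conjugated dienone, or the Lewis acid may cause oligomerisation or loss of the silyl ether. The fallback sets out from 25 and comes back at 30. 4-(Trimethylsilyl)but-3-yn-1-ol is converted (Tf2O, 2,6-lutidine) into 4-(trimethylsilyl)but-3-ynyl triflate F6. The lithium α′-enolate of 25 (LiN(iPr)2, THF, −78 °C) is alkylated with it to the 9-alkylated enone F7, the chain entering anti to CH3-10. Conjugate reduction with K[sBu3BH] gives the saturated ketone F8. K2CO3 in MeOH removes the alkynyl silyl group and equilibrates C9; the isomer with the equatorial side chain is 30, and its C9 epimer is separated and returned to the base.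

3. Step 6. What may go wrong: the β-ketal aldehyde may be over-oxidised or decompose under the hot dehydrogenation conditions. The fallback sets out from 11 and comes back at 13. The ring is oxidised before the alcohol: DDQ in dioxane at reflux dehydrogenates 11 to the dienone alcohol 4-{[2-(2-hydroxyethyl)-1,3-dioxolan-2-yl]methyl}-4-methylcyclohexa-2,5-dienone F9. Dess–Martin periodinane in CH2Cl2 at rt then gives 13, so the aldehyde never meets the hot oxidant.

Further compounds
F1 | step 7 | 7-methyl-1,4-dioxaspiro[4.5]decan-8-one (racemic) | CC1CC2(CCC1=O)OCCO2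
F2 | step 7 | imine of F1 with (S)-1-phenylethylamine | CC1CC2(CCC1=N[C@@H](C)c1ccccc1)OCCO2
F3 | step 7 | (S)-7-methyl-7-(3-oxobutyl)-1,4-dioxaspiro[4.5]decan-8-one | C1[C@](C)(CCC(C)=O)C(=O)CCC12OCCO2
F4 | step 7 | 8,8-ethylenedioxy-10-methyldecal-4-en-3-one | C1[C@]2(C)CCC(=O)C=C2CCC13OCCO3
F5 | step 7 | 8,8-ethylenedioxy-4,4,10-trimethyldecal-5-en-3-one | C1[C@]2(C)CCC(=O)C(C)(C)C2=CCC13OCCO3
F6 | step 18 | 4-(trimethylsilyl)but-3-ynyl trifluoromethanesulfonate | C[Si](C)(C)C#CCCOS(=O)(=O)C(F)(F)F
F7 | step 18 | 9-[4-(trimethylsilyl)but-3-ynyl] derivative of 25; side chain trans to CH3-10 | C[Si](C)(C)C#CCC[C@@H]1[C@]2(C)CC[C@@H](O[Si](C)(C)C(C)(C)C)C(C)(C)[C@H]2C=CC1=O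
F8 | step 18 | 9-[4-(trimethylsilyl)but-3-ynyl]-3-(tert-butyldimethylsilyloxy)-4,4,10-trimethyl-trans-decalin-8-one; side chain trans to CH3-10 | C[Si](C)(C)C#CCC[C@@H]1[C@]2(C)CC[C@@H](O[Si](C)(C)C(C)(C)C)C(C)(C)[C@H]2CCC1=O
F9 | step 6 | 4-{[2-(2-hydroxyethyl)-1,3-dioxolan-2-yl]methyl}-4-methylcyclohexa-2,5-dienone | CC1(CC2(CCO)OCCO2)C=CC(=O)C=C1
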